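## Retrosynthetic overview

1. The target comes from fluoride desilylation of its β-silyloxy ketone, which comes from oxidation of the side-chain carbinol. The aryl CO2Me is introduced late from an aryl bromide (Pd, CO, MeOH), so the dihydrofuran ester is the only carbonyl present when it is methylenated.
2. The six-membered ring is formed second and last: C4=C5 by ring-closing metathesis of a 1-methoxyvinyl group (from Petasis methylenation of the ester) with the vinyl group on C6.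
3. The dihydrofuran is formed first: C3–C3a by amine-catalysed intermolecular Michael addition of an acyclic β-keto ester to an aryl enone (the fragment union, sets C3), then iodine-mediated O-cyclisation (C2, trans) and MeCeCl2 addition (C(CH3)2OH).
4. The β-keto ester comes from two Evans boron aldol reactions on an (S)-4-benzyloxazolidinone imide (acrolein sets C6, 3-phenylpropanal sets C7), then Masamune–Brooks homologation.
5. The aryl enone comes from 5-bromosalicylaldehyde by silylation and Wittig olefination.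

Assumption: atom labels follow the benzofuran core (O1, C2, C3, C3a, C4–C7, C7a; the given SMILES is 2R,3R,6R,7R, 2,3-trans, 6,7-cis), and the facial sense of the amine catalyst in step 10 is assigned by analogy with its warfarin-type precedent (from memory, not checked).

Abbreviations: TBS = tert-butyldimethylsilyl, TES = triethylsilyl, TIPS = triisopropylsilyl, TMS = trimethylsilyl, OTf = trifluoromethanesulfonate.

## Route

Step 1
Reactants: 1 5-bromo-2-hydroxybenzaldehyde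
Product: 2 5-bromo-2-(triisopropylsilyloxy)benzaldehyde
Conditions: TIPSCl, imidazole, DMF, rt
Reagents that add atoms: chlorotriisopropylsilane, CC(C)[Si](Cl)(C(C)C)C(C)C
Why: Phenol silylation gives a bulky aryl silyl ether that survives the later amine, carbonate, organocerium and titanium steps and keeps the phenol from being iodinated in step 11; no stereocentre is involved.

Step 2
Reactants: 2 5-bromo-2-(triisopropylsilyloxy)benzaldehyde; 3 1-(triphenylphosphoranylidene)propan-2-one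
Product: 4 (E)-4-[5-bromo-2-(triisopropylsilyloxy)phenyl]but-3-en-2-one
Conditions: toluene, 100 °C
Reagents that add atoms: none
Why: Wittig olefination with a stabilised ylide gives the (E)-enone selectively under neutral conditions that leave the aryl bromide and silyl ether untouched.

Step 3
Reactants: 5 (S)-4-benzyl-3-(chloroacetyl)oxazolidin-2-one; 6 acrolein
Product: 8 (S)-4-benzyl-3-[(2S,3R)-2-chloro-3-hydroxypent-4-enoyl]oxazolidin-2-one, via dibutylboron Z-enolate 7 (not isolated)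
Conditions: Bu2BOTf, Et3N, CH2Cl2, −78 → 0 °C; then acrolein, −78 → 0 °C; pH 7 buffer, MeOH, H2O2
Reagents that add atoms: none
Why: Evans boron aldol reaction: the Z-enolate reacts through a chair transition state on the face away from the benzyl group, so the carbinol centre (later C6) is set as drawn and the chlorine (there only to give a controlled acetate-aldol equivalent) ends up syn.

Step 4
Reactants: 8 (S)-4-benzyl-3-[(2S,3R)-2-chloro-3-hydroxypent-4-enoyl]oxazolidin-2-one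
Product: 9 (S)-4-benzyl-3-[(3S)-3-hydroxypent-4-enoyl]oxazolidin-2-one
Conditions: Zn dust, AcOH, THF, rt
Reagents that add atoms: none
Why: Reductive dehalogenation of the α-chloro imide by zinc, with the zinc enolate protonated by acetic acid faster than it can eliminate, removes the chlorine without touching the carbinol centre (the descriptor changes only through ligand priorities).

Step 5
Reactants: 9 (S)-4-benzyl-3-[(3S)-3-hydroxypent-4-enoyl]oxazolidin-2-one
Product: 10 (S)-4-benzyl-3-[(3S)-3-(tert-butyldimethylsilyloxy)pent-4-enoyl]oxazolidin-2-one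
Conditions: TBSOTf, 2,6-lutidine, CH2Cl2, 0 °C
Reagents that add atoms: tert-butyldimethylsilyl trifluoromethanesulfonate, CC(C)(C)[Si](C)(C)OS(=O)(=O)C(F)(F)F
Why: Silylation of the secondary alcohol gives a TBS ether robust enough to stay on the C6 oxygen until the last step.

Step 6
Reactants: 10 (S)-4-benzyl-3-[(3S)-3-(tert-butyldimethylsilyloxy)pent-4-enoyl]oxazolidin-2-one; 11 3-phenylpropanal
Product: 13 (S)-4-benzyl-3-[(2R,3R)-2-[(1R)-1-(tert-butyldimethylsilyloxy)prop-2-en-1-yl]-3-hydroxy-5-phenylpentanoyl]oxazolidin-2-one, via dibutylboron Z-enolate 12 (not isolated)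
Conditions: Bu2BOTf, i-Pr2NEt, CH2Cl2, −78 → 0 °C; then 3-phenylpropanal, −78 → 0 °C; pH 7 buffer, MeOH, H2O2
Reagents that add atoms: none
Why: Evans syn-aldol reaction: the auxiliary-controlled Z-boron enolate (which does not expel the β-silyloxy group) adds through a chair transition state and sets the future C7 centre (R) and the side-chain carbinol, with the existing silyloxy centre only a spectator, so the later ring bears the C6 oxygen and the C7 side chain cis.

Step 7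
Reactants: 13 (S)-4-benzyl-3-[(2R,3R)-2-[(1R)-1-(tert-butyldimethylsilyloxy)prop-2-en-1-yl]-3-hydroxy-5-phenylpentanoyl]oxazolidin-2-one
Product: 14 (S)-4-benzyl-3-[(2R,3R)-2-[(1R)-1-(tert-butyldimethylsilyloxy)prop-2-en-1-yl]-5-phenyl-3-(triethylsilyloxy)pentanoyl]oxazolidin-2-one
Conditions: TESOTf, 2,6-lutidine, CH2Cl2, −78 °C
Reagents that add atoms: triethylsilyl trifluoromethanesulfonate, CC[Si](CC)(CC)OS(=O)(=O)C(F)(F)F
Why: Silylation of the aldol hydroxyl as a TES ether, which can later be removed in the presence of the TBS and aryl TIPS ethers and prevents lactonisation onto the ester introduced in step 9.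

Step 8
Reactants: 14 (S)-4-benzyl-3-[(2R,3R)-2-[(1R)-1-(tert-butyldimethylsilyloxy)prop-2-en-1-yl]-5-phenyl-3-(triethylsilyloxy)pentanoyl]oxazolidin-2-one
Product: 16 (2R,3R)-2-[(1R)-1-(tert-butyldimethylsilyloxy)prop-2-en-1-yl]-5-phenyl-3-(triethylsilyloxy)pentanoic acid, via peroxy acid 15 (not isolated)
Conditions: LiOH, H2O2, THF/H2O, 0 °C; then Na2SO3; then 1 M HCl
Reagents that add atoms: hydrogen peroxide (acting as LiOOH), OO
Why: Auxiliary removal by lithium hydroperoxide (nucleophilic acyl substitution at the exocyclic imide carbonyl, peracid reduced by sulfite) gives the acid without epimerising the α-centre.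

Step 9
Reactants: 16 (2R,3R)-2-[(1R)-1-(tert-butyldimethylsilyloxy)prop-2-en-1-yl]-5-phenyl-3-(triethylsilyloxy)pentanoic acid; 17 potassium methyl malonate
Product: 19 methyl (4R,5R)-4-[(1R)-1-(tert-butyldimethylsilyloxy)prop-2-en-1-yl]-3-oxo-7-phenyl-5-(triethylsilyloxy)heptanoate, via acyl imidazolide 18 (not isolated)
Conditions: CDI, THF, rt; then potassium methyl malonate, MgCl2, Et3N, MeCN, rt → 40 °C; then 1 M HCl
Reagents that add atoms: none
Why: Masamune–Brooks homologation (C-acylation of the magnesium malonate half-ester by the acyl imidazolide, then decarboxylation; a decarboxylative Claisen condensation) builds the β-keto ester under near-neutral conditions, and enolisation occurs at the doubly activated CH2 rather than at the stereogenic α′-carbon.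

Step 10
Reactants: 19 methyl (4R,5R)-4-[(1R)-1-(tert-butyldimethylsilyloxy)prop-2-en-1-yl]-3-oxo-7-phenyl-5-(triethylsilyloxy)heptanoate; 4 (E)-4-[5-bromo-2-(triisopropylsilyloxy)phenyl]but-3-en-2-one
Product: 20 methyl (3S)-3-[5-bromo-2-(triisopropylsilyloxy)phenyl]-2-[(2R,3R)-2-[(1R)-1-(tert-butyldimethylsilyloxy)prop-2-en-1-yl]-5-phenyl-3-(triethylsilyloxy)pentanoyl]-5-oxohexanoate (both C-2 epimers)
Conditions: 9-amino-9-deoxy-epi-quinidine (20 mol%), CF3CO2H (40 mol%), THF, rt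
Reagents that add atoms: none
Why: Intermolecular asymmetric Michael addition under iminium activation: the cinchona primary amine (the pseudo-enantiomer of the quinine-derived amine used for (S)-warfarin-type additions) shields one face of the enone iminium ion so the benzylic centre (C3 of the target) is set by the catalyst, the dicarbonyl carbon stays epimeric because it becomes sp2 in step 11, and the hindered ketone disfavours a follow-up aldol.

Step 11
Reactants: 20 methyl (3S)-3-[5-bromo-2-(triisopropylsilyloxy)phenyl]-2-[(2R,3R)-2-[(1R)-1-(tert-butyldimethylsilyloxy)prop-2-en-1-yl]-5-phenyl-3-(triethylsilyloxy)pentanoyl]-5-oxohexanoate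
Product: 22 methyl (4R,5R)-5-acetyl-4-[5-bromo-2-(triisopropylsilyloxy)phenyl]-2-[(3R,4R,5R)-3-(tert-butyldimethylsilyloxy)-7-phenyl-5-(triethylsilyloxy)hept-1-en-4-yl]-4,5-dihydrofuran-3-carboxylate, via α-iodo ketone 21 (not isolated)
Conditions: I2, K2CO3, MeCN, 0 °C → rt
Reagents that add atoms: none
Why: Iodine-mediated oxidative cyclisation: reversible C-iodination funnels through the α-iodo methyl ketone, which is displaced by the β-keto ester enolate oxygen (5-exo-tet O-alkylation, so the ring oxygen is unambiguously the ketone oxygen), and the new centre next to the acetyl group is epimerisable and settles trans to the aryl group.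

Step 12
Reactants: 22 methyl (4R,5R)-5-acetyl-4-[5-bromo-2-(triisopropylsilyloxy)phenyl]-2-[(3R,4R,5R)-3-(tert-butyldimethylsilyloxy)-7-phenyl-5-(triethylsilyloxy)hept-1-en-4-yl]-4,5-dihydrofuran-3-carboxylate
Product: 23 methyl (4R,5R)-4-[5-bromo-2-(triisopropylsilyloxy)phenyl]-2-[(3R,4R,5R)-3-(tert-butyldimethylsilyloxy)-7-phenyl-5-(triethylsilyloxy)hept-1-en-4-yl]-5-(2-hydroxypropan-2-yl)-4,5-dihydrofuran-3-carboxylate
Conditions: MeMgBr, CeCl3, THF, −78 °C
Reagents that add atoms: methylmagnesium bromide, C[Mg]Br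
Why: Organocerium 1,2-addition to the methyl ketone is chemoselective over the unreactive vinylogous carbonate ester, and the weakly basic reagent does not epimerise the adjacent centre; no new stereocentre is formed.

Step 13
Reactants: 23 methyl (4R,5R)-4-[5-bromo-2-(triisopropylsilyloxy)phenyl]-2-[(3R,4R,5R)-3-(tert-butyldimethylsilyloxy)-7-phenyl-5-(triethylsilyloxy)hept-1-en-4-yl]-5-(2-hydroxypropan-2-yl)-4,5-dihydrofuran-3-carboxylate
Product: 24 methyl (4R,5R)-4-[5-bromo-2-(triisopropylsilyloxy)phenyl]-2-[(3R,4R,5R)-3-(tert-butyldimethylsilyloxy)-7-phenyl-5-(triethylsilyloxy)hept-1-en-4-yl]-5-[2-(trimethylsilyloxy)propan-2-yl]-4,5-dihydrofuran-3-carboxylate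
Conditions: TMSOTf, 2,6-lutidine, CH2Cl2, −78 → 0 °C
Reagents that add atoms: trimethylsilyl trifluoromethanesulfonate, C[Si](C)(C)OS(=O)(=O)C(F)(F)F
Why: Silylation of the tertiary alcohol removes the only acidic proton before the titanium reagent of step 14 is used.

Step 14
Reactants: 24 methyl (4R,5R)-4-[5-bromo-2-(triisopropylsilyloxy)phenyl]-2-[(3R,4R,5R)-3-(tert-butyldimethylsilyloxy)-7-phenyl-5-(triethylsilyloxy)hept-1-en-4-yl]-5-[2-(trimethylsilyloxy)propan-2-yl]-4,5-dihydrofuran-3-carboxylate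
Product: 25 (2R,3R)-3-[5-bromo-2-(triisopropylsilyloxy)phenyl]-5-[(3R,4R,5R)-3-(tert-butyldimethylsilyloxy)-7-phenyl-5-(triethylsilyloxy)hept-1-en-4-yl]-4-(1-methoxyethenyl)-2-[2-(trimethylsilyloxy)propan-2-yl]-2,3-dihydrofuran
Conditions: Cp2TiMe2 (3 equiv), toluene, 70 °C, dark; filtration through basic alumina
Reagents that add atoms: dimethyltitanocene Cp2TiMe2, C[Ti](C)(C1C=CC=C1)C1C=CC=C1
Why: Petasis methylenation (titanium methylidene carbonyl olefination) converts the ester, the only carbonyl group in the molecule because the arene still carries bromine instead of its ester, into the methyl enol ether under non-acidic conditions.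

Step 15
Reactants: 25 (2R,3R)-3-[5-bromo-2-(triisopropylsilyloxy)phenyl]-5-[(3R,4R,5R)-3-(tert-butyldimethylsilyloxy)-7-phenyl-5-(triethylsilyloxy)hept-1-en-4-yl]-4-(1-methoxyethenyl)-2-[2-(trimethylsilyloxy)propan-2-yl]-2,3-dihydrofuran
Product: 26 (2R,3R,6R,7R)-3-[5-bromo-2-(triisopropylsilyloxy)phenyl]-6-(tert-butyldimethylsilyloxy)-4-methoxy-7-[(1R)-3-phenyl-1-(triethylsilyloxy)propyl]-2-[2-(trimethylsilyloxy)propan-2-yl]-2,3,6,7-tetrahydro-1-benzofuran
Conditions: second-generation Grubbs catalyst RuCl2(=CHPh)(PCy3)(H2IMes) (10 mol%), toluene, 70 °C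
Reagents that add atoms: none
Why: Ring-closing metathesis between the terminal vinyl group and the 1-methoxyvinyl group (loss of ethene) closes the six-membered ring and delivers the C4=C5 methyl enol ether directly, with the ring-oxygen regiochemistry fixed and no stereocentre touched.

Step 16
Reactants: 26 (2R,3R,6R,7R)-3-[5-bromo-2-(triisopropylsilyloxy)phenyl]-6-(tert-butyldimethylsilyloxy)-4-methoxy-7-[(1R)-3-phenyl-1-(triethylsilyloxy)propyl]-2-[2-(trimethylsilyloxy)propan-2-yl]-2,3,6,7-tetrahydro-1-benzofuran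
Product: 27 methyl 3-[(2R,3R,6R,7R)-6-(tert-butyldimethylsilyloxy)-4-methoxy-7-[(1R)-3-phenyl-1-(triethylsilyloxy)propyl]-2-[2-(trimethylsilyloxy)propan-2-yl]-2,3,6,7-tetrahydro-1-benzofuran-3-yl]-4-(triisopropylsilyloxy)benzoate
Conditions: Pd(OAc)2 (5 mol%), Xantphos (10 mol%), CO (1 atm), MeOH, Et3N, toluene, 70 °C
Reagents that add atoms: carbon monoxide, [C-]#[O+]; methanol, CO
Why: Palladium-catalysed methoxycarbonylation of the aryl bromide (oxidative addition, CO insertion, methanolysis) installs the benzoate under basic conditions that the acid-labile dienol ether tolerates, at a stage with no ketone present.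

Step 17
Reactants: 27 methyl 3-[(2R,3R,6R,7R)-6-(tert-butyldimethylsilyloxy)-4-methoxy-7-[(1R)-3-phenyl-1-(triethylsilyloxy)propyl]-2-[2-(trimethylsilyloxy)propan-2-yl]-2,3,6,7-tetrahydro-1-benzofuran-3-yl]-4-(triisopropylsilyloxy)benzoate
Product: 28 methyl 3-[(2R,3R,6R,7R)-6-(tert-butyldimethylsilyloxy)-7-[(1R)-1-hydroxy-3-phenylpropyl]-2-(2-hydroxypropan-2-yl)-4-methoxy-2,3,6,7-tetrahydro-1-benzofuran-3-yl]-4-(triisopropylsilyloxy)benzoate
Conditions: Et3N·3HF, Et3N, THF (anhydrous), 0 °C → rt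
Reagents that add atoms: none
Why: Selective desilylation: the mild fluoride source cleaves the secondary TES and tertiary TMS ethers while the hindered secondary TBS ether and the aryl TIPS ether persist, and the anhydrous amine-buffered medium spares the dienol ether.

Step 18
Reactants: 28 methyl 3-[(2R,3R,6R,7R)-6-(tert-butyldimethylsilyloxy)-7-[(1R)-1-hydroxy-3-phenylpropyl]-2-(2-hydroxypropan-2-yl)-4-methoxy-2,3,6,7-tetrahydro-1-benzofuran-3-yl]-4-(triisopropylsilyloxy)benzoate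
Product: 29 methyl 3-[(2R,3R,6R,7R)-6-(tert-butyldimethylsilyloxy)-2-(2-hydroxypropan-2-yl)-4-methoxy-7-(3-phenylpropanoyl)-2,3,6,7-tetrahydro-1-benzofuran-3-yl]-4-(triisopropylsilyloxy)benzoate
Conditions: (n-Pr4N)(RuO4) (5 mol%), NMO, 4 Å molecular sieves, CH2Cl2, rt
Reagents that add atoms: none
Why: Ley–Griffith oxidation of the only free secondary alcohol gives the ketone under neutral conditions (tertiary alcohol inert, no acid by-product to hydrolyse the dienol ether, no base strong enough to epimerise C7).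

Step 19
Reactants: 29 methyl 3-[(2R,3R,6R,7R)-6-(tert-butyldimethylsilyloxy)-2-(2-hydroxypropan-2-yl)-4-methoxy-7-(3-phenylpropanoyl)-2,3,6,7-tetrahydro-1-benzofuran-3-yl]-4-(triisopropylsilyloxy)benzoate
Product: 30 methyl 4-hydroxy-3-[(2R,3R,6R,7R)-6-hydroxy-2-(2-hydroxypropan-2-yl)-4-methoxy-7-(3-phenylpropanoyl)-2,3,6,7-tetrahydro-1-benzofuran-3-yl]benzoate
Conditions: Bu4NF, AcOH (1:1), THF, 0 °C → rt
Reagents that add atoms: none
Why: Fluoride-mediated desilylation removes the aryl TIPS and the C6 TBS groups, with acetic acid buffering the fluoride so that E1cB loss of the C6 oxygen (which would aromatise the ring) is suppressed; all four stereocentres are already in place.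

## Compound list

1 | 5-bromo-2-hydroxybenzaldehyde | O=Cc1cc(Br)ccc1O | starting material
2 | 5-bromo-2-(triisopropylsilyloxy)benzaldehyde | O=Cc1cc(Br)ccc1O[Si](C(C)C)(C(C)C)C(C)C | intermediate
3 | 1-(triphenylphosphoranylidene)propan-2-one | CC(=O)C=P(c1ccccc1)(c1ccccc1)c1ccccc1 | starting material
4 | (E)-4-[5-bromo-2-(triisopropylsilyloxy)phenyl]but-3-en-2-one | CC(=O)/C=C/c1cc(Br)ccc1O[Si](C(C)C)(C(C)C)C(C)C | intermediate
5 | (S)-4-benzyl-3-(chloroacetyl)oxazolidin-2-one | ClCC(=O)N1C(=O)OC[C@@H]1Cc1ccccc1 | starting material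
6 | acrolein (prop-2-enal) | C=CC=O | starting material
7 | dibutylboron Z-enolate of 5 | Cl/C=C(\OB(CCCC)CCCC)N1C(=O)OC[C@@H]1Cc1ccccc1 | intermediate (not isolated)
8 | (S)-4-benzyl-3-[(2S,3R)-2-chloro-3-hydroxypent-4-enoyl]oxazolidin-2-one | C=C[C@@H](O)[C@H](Cl)C(=O)N1C(=O)OC[C@@H]1Cc1ccccc1 | intermediate
9 | (S)-4-benzyl-3-[(3S)-3-hydroxypent-4-enoyl]oxazolidin-2-one | C=C[C@@H](O)CC(=O)N1C(=O)OC[C@@H]1Cc1ccccc1 | intermediate
10 | (S)-4-benzyl-3-[(3S)-3-(tert-butyldimethylsilyloxy)pent-4-enoyl]oxazolidin-2-one | C=C[C@@H](O[Si](C)(C)C(C)(C)C)CC(=O)N1C(=O)OC[C@@H]1Cc1ccccc1 | intermediate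
11 | 3-phenylpropanal | O=CCCc1ccccc1 | starting material
12 | dibutylboron Z-enolate of 10 | C=C[C@@H](O[Si](C)(C)C(C)(C)C)/C=C(\OB(CCCC)CCCC)N1C(=O)OC[C@@H]1Cc1ccccc1 | intermediate (not isolated)
13 | (S)-4-benzyl-3-[(2R,3R)-2-[(1R)-1-(tert-butyldimethylsilyloxy)prop-2-en-1-yl]-3-hydroxy-5-phenylpentanoyl]oxazolidin-2-one | C=C[C@@H](O[Si](C)(C)C(C)(C)C)[C@@H]([C@H](O)CCc1ccccc1)C(=O)N1C(=O)OC[C@@H]1Cc1ccccc1 | intermediate
14 | (S)-4-benzyl-3-[(2R,3R)-2-[(1R)-1-(tert-butyldimethylsilyloxy)prop-2-en-1-yl]-5-phenyl-3-(triethylsilyloxy)pentanoyl]oxazolidin-2-one | C=C[C@@H](O[Si](C)(C)C(C)(C)C)[C@@H]([C@H](O[Si](CC)(CC)CC)CCc1ccccc1)C(=O)N1C(=O)OC[C@@H]1Cc1ccccc1 | intermediate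
15 | (2R,3R)-2-[(1R)-1-(tert-butyldimethylsilyloxy)prop-2-en-1-yl]-5-phenyl-3-(triethylsilyloxy)pentaneperoxoic acid | C=C[C@@H](O[Si](C)(C)C(C)(C)C)[C@@H]([C@H](O[Si](CC)(CC)CC)CCc1ccccc1)C(=O)OO | intermediate (not isolated)
16 | (2R,3R)-2-[(1R)-1-(tert-butyldimethylsilyloxy)prop-2-en-1-yl]-5-phenyl-3-(triethylsilyloxy)pentanoic acid | C=C[C@@H](O[Si](C)(C)C(C)(C)C)[C@@H]([C@H](O[Si](CC)(CC)CC)CCc1ccccc1)C(=O)O | intermediate
17 | potassium methyl malonate (potassium 3-methoxy-3-oxopropanoate) | COC(=O)CC(=O)[O-].[K+] | starting material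
18 | N-acylimidazole (imidazolide) of acid 16 | C=C[C@@H](O[Si](C)(C)C(C)(C)C)[C@@H]([C@H](O[Si](CC)(CC)CC)CCc1ccccc1)C(=O)n1ccnc1 | intermediate (not isolated)
19 | methyl (4R,5R)-4-[(1R)-1-(tert-butyldimethylsilyloxy)prop-2-en-1-yl]-3-oxo-7-phenyl-5-(triethylsilyloxy)heptanoate | C=C[C@@H](O[Si](C)(C)C(C)(C)C)[C@@H]([C@H](O[Si](CC)(CC)CC)CCc1ccccc1)C(=O)CC(=O)OC | intermediate
20 | methyl (3S)-3-[5-bromo-2-(triisopropylsilyloxy)phenyl]-2-[(2R,3R)-2-[(1R)-1-(tert-butyldimethylsilyloxy)prop-2-en-1-yl]-5-phenyl-3-(triethylsilyloxy)pentanoyl]-5-oxohexanoate (both C-2 epimers) | C=C[C@@H](O[Si](C)(C)C(C)(C)C)[C@@H]([C@H](O[Si](CC)(CC)CC)CCc1ccccc1)C(=O)C(C(=O)OC)[C@H](CC(C)=O)c1cc(Br)ccc1O[Si](C(C)C)(C(C)C)C(C)C | intermediate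
21 | 4-iodo derivative of 20 (α-iodo methyl ketone, epimers at C-2 and C-4) | C=C[C@@H](O[Si](C)(C)C(C)(C)C)[C@@H]([C@H](O[Si](CC)(CC)CC)CCc1ccccc1)C(=O)C(C(=O)OC)[C@H](C(I)C(C)=O)c1cc(Br)ccc1O[Si](C(C)C)(C(C)C)C(C)C | intermediate (not isolated)
22 | methyl (4R,5R)-5-acetyl-4-[5-bromo-2-(triisopropylsilyloxy)phenyl]-2-[(3R,4R,5R)-3-(tert-butyldimethylsilyloxy)-7-phenyl-5-(triethylsilyloxy)hept-1-en-4-yl]-4,5-dihydrofuran-3-carboxylate | CC(=O)[C@@H]1OC(=C([C@H]1c1cc(Br)ccc1O[Si](C(C)C)(C(C)C)C(C)C)C(=O)OC)[C@@H]([C@H](O[Si](C)(C)C(C)(C)C)C=C)[C@H](O[Si](CC)(CC)CC)CCc1ccccc1 | intermediate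
23 | methyl (4R,5R)-4-[5-bromo-2-(triisopropylsilyloxy)phenyl]-2-[(3R,4R,5R)-3-(tert-butyldimethylsilyloxy)-7-phenyl-5-(triethylsilyloxy)hept-1-en-4-yl]-5-(2-hydroxypropan-2-yl)-4,5-dihydrofuran-3-carboxylate | CC(C)(O)[C@@H]1OC(=C([C@H]1c1cc(Br)ccc1O[Si](C(C)C)(C(C)C)C(C)C)C(=O)OC)[C@@H]([C@H](O[Si](C)(C)C(C)(C)C)C=C)[C@H](O[Si](CC)(CC)CC)CCc1ccccc1 | intermediate
24 | methyl (4R,5R)-4-[5-bromo-2-(triisopropylsilyloxy)phenyl]-2-[(3R,4R,5R)-3-(tert-butyldimethylsilyloxy)-7-phenyl-5-(triethylsilyloxy)hept-1-en-4-yl]-5-[2-(trimethylsilyloxy)propan-2-yl]-4,5-dihydrofuran-3-carboxylate | CC(C)(O[Si](C)(C)C)[C@@H]1OC(=C([C@H]1c1cc(Br)ccc1O[Si](C(C)C)(C(C)C)C(C)C)C(=O)OC)[C@@H]([C@H](O[Si](C)(C)C(C)(C)C)C=C)[C@H](O[Si](CC)(CC)CC)CCc1ccccc1 | intermediate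
25 | (2R,3R)-3-[5-bromo-2-(triisopropylsilyloxy)phenyl]-5-[(3R,4R,5R)-3-(tert-butyldimethylsilyloxy)-7-phenyl-5-(triethylsilyloxy)hept-1-en-4-yl]-4-(1-methoxyethenyl)-2-[2-(trimethylsilyloxy)propan-2-yl]-2,3-dihydrofuran | CC(C)(O[Si](C)(C)C)[C@@H]1OC(=C([C@H]1c1cc(Br)ccc1O[Si](C(C)C)(C(C)C)C(C)C)C(=C)OC)[C@@H]([C@H](O[Si](C)(C)C(C)(C)C)C=C)[C@H](O[Si](CC)(CC)CC)CCc1ccccc1 | intermediate
26 | (2R,3R,6R,7R)-3-[5-bromo-2-(triisopropylsilyloxy)phenyl]-6-(tert-butyldimethylsilyloxy)-4-methoxy-7-[(1R)-3-phenyl-1-(triethylsilyloxy)propyl]-2-[2-(trimethylsilyloxy)propan-2-yl]-2,3,6,7-tetrahydro-1-benzofuran | Brc1ccc(O[Si](C(C)C)(C(C)C)C(C)C)c([C@@H]2C3=C(O[C@H]2C(C)(C)O[Si](C)(C)C)[C@H]([C@H](O[Si](CC)(CC)CC)CCc2ccccc2)[C@H](O[Si](C)(C)C(C)(C)C)C=C3OC)c1 | intermediate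
27 | methyl 3-[(2R,3R,6R,7R)-6-(tert-butyldimethylsilyloxy)-4-methoxy-7-[(1R)-3-phenyl-1-(triethylsilyloxy)propyl]-2-[2-(trimethylsilyloxy)propan-2-yl]-2,3,6,7-tetrahydro-1-benzofuran-3-yl]-4-(triisopropylsilyloxy)benzoate | COC(=O)c1ccc(O[Si](C(C)C)(C(C)C)C(C)C)c([C@@H]2C3=C(O[C@H]2C(C)(C)O[Si](C)(C)C)[C@H]([C@H](O[Si](CC)(CC)CC)CCc2ccccc2)[C@H](O[Si](C)(C)C(C)(C)C)C=C3OC)c1 | intermediate
28 | methyl 3-[(2R,3R,6R,7R)-6-(tert-butyldimethylsilyloxy)-7-[(1R)-1-hydroxy-3-phenylpropyl]-2-(2-hydroxypropan-2-yl)-4-methoxy-2,3,6,7-tetrahydro-1-benzofuran-3-yl]-4-(triisopropylsilyloxy)benzoate | COC(=O)c1ccc(O[Si](C(C)C)(C(C)C)C(C)C)c([C@@H]2C3=C(O[C@H]2C(C)(C)O)[C@H]([C@H](O)CCc2ccccc2)[C@H](O[Si](C)(C)C(C)(C)C)C=C3OC)c1 | intermediate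
29 | methyl 3-[(2R,3R,6R,7R)-6-(tert-butyldimethylsilyloxy)-2-(2-hydroxypropan-2-yl)-4-methoxy-7-(3-phenylpropanoyl)-2,3,6,7-tetrahydro-1-benzofuran-3-yl]-4-(triisopropylsilyloxy)benzoate | COC(=O)c1ccc(O[Si](C(C)C)(C(C)C)C(C)C)c([C@@H]2C3=C(O[C@H]2C(C)(C)O)[C@H](C(=O)CCc2ccccc2)[C@H](O[Si](C)(C)C(C)(C)C)C=C3OC)c1 | intermediate
30 | methyl 4-hydroxy-3-[(2R,3R,6R,7R)-6-hydroxy-2-(2-hydroxypropan-2-yl)-4-methoxy-7-(3-phenylpropanoyl)-2,3,6,7-tetrahydro-1-benzofuran-3-yl]benzoate | COC(=O)c1ccc(O)c([C@@H]2C3=C(O[C@H]2C(C)(C)O)[C@H](C(=O)CCc2ccccc2)[C@H](O)C=C3OC)c1 | target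

## Step count and risks

Total steps: 19. Longest linear sequence: 17 steps (from 5 to 30, steps 3 to 19); the aryl enone 4 is made in 2 steps and joins at step 10.

Steps most likely to fail:

The oxidative cyclisation of step 11 is the first risk. Iodination could instead lead to a cyclopropane by C-alkylation, to ring closure through the wrong oxygen, or to iodoetherification of the vinyl group. The fallback sets out from β-keto ester 19 and aldehyde 2. A Knoevenagel condensation (piperidine, AcOH, toluene, 4 Å molecular sieves) gives methyl (4R,5R)-2-[[5-bromo-2-(triisopropylsilyloxy)phenyl]methylidene]-4-[(1R)-1-(tert-butyldimethylsilyloxy)prop-2-en-1-yl]-3-oxo-7-phenyl-5-(triethylsilyloxy)heptanoate F1. Treatment with 1-(2-oxopropyl)pyridinium chloride and Et3N in MeCN then closes the ring: the pyridinium ylide adds in Michael fashion and the enolate oxygen displaces pyridine. This gives the trans-dihydrofuran constitution without ambiguity, but with no facial control, so 22 is formed together with methyl (4S,5S)-5-acetyl-4-[5-bromo-2-(triisopropylsilyloxy)phenyl]-2-[(3R,4R,5R)-3-(tert-butyldimethylsilyloxy)-7-phenyl-5-(triethylsilyloxy)hept-1-en-4-yl]-4,5-dihydrofuran-3-carboxylate F2 and the two are separated by chromatography. The route is rejoined at 22.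

The ring-closing metathesis of step 15 is the second risk. The 1,1-disubstituted, electron-rich enol ether is a slow metathesis partner and ruthenium hydrides can isomerise the diene. The fallback sets out from ester 24 and uses a titanium-alkylidene olefinic-ester cyclisation (TiCl4, TMEDA, Zn, PbCl2, CH3CHBr2, THF/CH2Cl2). The titanium ethylidene exchanges with the terminal vinyl group and the new titanium alkylidene olefinates the ester carbonyl intramolecularly, so the methoxy-substituted ring alkene is formed in one operation. This arrives directly at 26 and makes no new compound (F0).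

The final desilylation of step 19 is the third risk. Fluoride can trigger E1cB loss of the C6 silyloxy or hydroxy group from the β-oxygenated ketone, and the resulting diene aromatises irreversibly. The fallback moves the ring closure to the very end, so that the fluoride step is run on an acyclic aldol that cannot aromatise. It sets out from methoxydiene 25 and runs as follows:
- Methoxycarbonylation as in step 16 gives methyl 3-[(2R,3R)-5-[(3R,4R,5R)-3-(tert-butyldimethylsilyloxy)-7-phenyl-5-(triethylsilyloxy)hept-1-en-4-yl]-4-(1-methoxyethenyl)-2-[2-(trimethylsilyloxy)propan-2-yl]-2,3-dihydrofuran-3-yl]-4-(triisopropylsilyloxy)benzoate F3.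
- Et3N·3HF gives methyl 3-[(2R,3R)-5-[(3R,4R,5R)-3-(tert-butyldimethylsilyloxy)-5-hydroxy-7-phenylhept-1-en-4-yl]-2-(2-hydroxypropan-2-yl)-4-(1-methoxyethenyl)-2,3-dihydrofuran-3-yl]-4-(triisopropylsilyloxy)benzoate F4.
- (n-Pr4N)(RuO4) with NMO gives methyl 3-[(2R,3R)-5-[(3R,4R)-3-(tert-butyldimethylsilyloxy)-5-oxo-7-phenylhept-1-en-4-yl]-2-(2-hydroxypropan-2-yl)-4-(1-methoxyethenyl)-2,3-dihydrofuran-3-yl]-4-(triisopropylsilyloxy)benzoate F5.
- Bu4NF with AcOH gives methyl 4-hydroxy-3-[(2R,3R)-5-[(3R,4R)-3-hydroxy-5-oxo-7-phenylhept-1-en-4-yl]-2-(2-hydroxypropan-2-yl)-4-(1-methoxyethenyl)-2,3-dihydrofuran-3-yl]benzoate F6.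
- Ring-closing metathesis with second-generation Grubbs catalyst RuCl2(=CHPh)(PCy3)(H2IMes) in toluene then closes the six-membered ring as the last, neutral operation and arrives at 30.

Further compounds

F1 | step 11 | methyl (4R,5R)-2-[[5-bromo-2-(triisopropylsilyloxy)phenyl]methylidene]-4-[(1R)-1-(tert-butyldimethylsilyloxy)prop-2-en-1-yl]-3-oxo-7-phenyl-5-(triethylsilyloxy)heptanoate (E/Z mixture) | C=C[C@@H](O[Si](C)(C)C(C)(C)C)[C@@H]([C@H](O[Si](CC)(CC)CC)CCc1ccccc1)C(=O)C(=Cc1cc(Br)ccc1O[Si](C(C)C)(C(C)C)C(C)C)C(=O)OC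
F2 | step 11 | methyl (4S,5S)-5-acetyl-4-[5-bromo-2-(triisopropylsilyloxy)phenyl]-2-[(3R,4R,5R)-3-(tert-butyldimethylsilyloxy)-7-phenyl-5-(triethylsilyloxy)hept-1-en-4-yl]-4,5-dihydrofuran-3-carboxylate | CC(=O)[C@H]1OC(=C([C@@H]1c1cc(Br)ccc1O[Si](C(C)C)(C(C)C)C(C)C)C(=O)OC)[C@@H]([C@H](O[Si](C)(C)C(C)(C)C)C=C)[C@H](O[Si](CC)(CC)CC)CCc1ccccc1
F0 | step 15 | none | none
F3 | step 19 | methyl 3-[(2R,3R)-5-[(3R,4R,5R)-3-(tert-butyldimethylsilyloxy)-7-phenyl-5-(triethylsilyloxy)hept-1-en-4-yl]-4-(1-methoxyethenyl)-2-[2-(trimethylsilyloxy)propan-2-yl]-2,3-dihydrofuran-3-yl]-4-(triisopropylsilyloxy)benzoate | CC(C)(O[Si](C)(C)C)[C@@H]1OC(=C([C@H]1c1cc(C(=O)OC)ccc1O[Si](C(C)C)(C(C)C)C(C)C)C(=C)OC)[C@@H]([C@H](O[Si](C)(C)C(C)(C)C)C=C)[C@H](O[Si](CC)(CC)CC)CCc1ccccc1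
F4 | step 19 | methyl 3-[(2R,3R)-5-[(3R,4R,5R)-3-(tert-butyldimethylsilyloxy)-5-hydroxy-7-phenylhept-1-en-4-yl]-2-(2-hydroxypropan-2-yl)-4-(1-methoxyethenyl)-2,3-dihydrofuran-3-yl]-4-(triisopropylsilyloxy)benzoate | CC(C)(O)[C@@H]1OC(=C([C@H]1c1cc(C(=O)OC)ccc1O[Si](C(C)C)(C(C)C)C(C)C)C(=C)OC)[C@@H]([C@H](O[Si](C)(C)C(C)(C)C)C=C)[C@H](O)CCc1ccccc1
F5 | step 19 | methyl 3-[(2R,3R)-5-[(3R,4R)-3-(tert-butyldimethylsilyloxy)-5-oxo-7-phenylhept-1-en-4-yl]-2-(2-hydroxypropan-2-yl)-4-(1-methoxyethenyl)-2,3-dihydrofuran-3-yl]-4-(triisopropylsilyloxy)benzoate | CC(C)(O)[C@@H]1OC(=C([C@H]1c1cc(C(=O)OC)ccc1O[Si](C(C)C)(C(C)C)C(C)C)C(=C)OC)[C@@H]([C@H](O[Si](C)(C)C(C)(C)C)C=C)C(=O)CCc1ccccc1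
F6 | step 19 | methyl 4-hydroxy-3-[(2R,3R)-5-[(3R,4R)-3-hydroxy-5-oxo-7-phenylhept-1-en-4-yl]-2-(2-hydroxypropan-2-yl)-4-(1-methoxyethenyl)-2,3-dihydrofuran-3-yl]benzoate | CC(C)(O)[C@@H]1OC(=C([C@H]1c1cc(C(=O)OC)ccc1O)C(=C)OC)[C@@H]([C@H](O)C=C)C(=O)CCc1ccccc1
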